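The route disconnects the C4–C5 bond of ring A (C10, C1, C2, C3, C4, C5). It exploits two features of that ring: the gem-dimethyl carbon C4, a latent tertiary cation next to C5, and the trisubstituted C1=C10 alkene, the site of proton loss from a C10 cation. In one operation, a protonative cation–olefin cyclization of a ring B cyclohexene carrying a 4-methylpent-3-enyl chain on C10 closes ring A last, sets C5 and delivers the C1=C10 alkene. The precursor is a monocyclic diene ester. Its C8/C9 stereocentres come from an asymmetric conjugate methylation followed by enolate methylation, C13 from monomethyl (R)-3-methylglutarate, and the glyceryl unit from (S)-solketal.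

Key step: step 7

Remarks:
- Halimane numbering is used: ring A is C1, C2, C3, C4, C5, C10; ring B is C5 to C10; the side chain is C11 to C16; C17 is on C8, C18/C19 on C4 and C20 on C9.
- The target is taken as drawn: 5S, 8R, 9R, 13R, glyceryl C2 (R). This puts the C8 and C9 methyl groups trans and the C9 side chain cis to the C8 methyl.
- Compounds 1, 4, 11 and 16 are taken as commercially available.
- In step 4 the ligand enantiomer is the one that delivers methyl to the face giving 8R; the sense of induction has to be confirmed on a model enone.

Step 1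
Reactants: 1 monomethyl (R)-3-methylglutarate
Product: 2 methyl (3R)-5-hydroxy-3-methylpentanoate
Conditions: BH3·SMe2, THF, 0 °C to rt; MeOH quench
Reagents that add atoms: none
Why: Chemoselective borane reduction of a carboxylic acid (acyloxyborane pathway) in the presence of a methyl ester should give the primary alcohol without touching the C13 stereocentre; the product is used promptly to avoid lactonization.

Step 2
Reactants: 2 methyl (3R)-5-hydroxy-3-methylpentanoate
Product: 3 methyl (3S)-5-iodo-3-methylpentanoate
Conditions: I2, PPh3, imidazole, CH2Cl2, 0 °C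
Reagents that add atoms: iodine, II
Why: Appel-type iodination proceeds by SN2 displacement at the primary carbinol carbon, so the stereocentre is untouched (its descriptor changes to S only through the CIP priorities).

Step 3
Reactants: 3 methyl (3S)-5-iodo-3-methylpentanoate; 4 2-iodocyclohex-2-en-1-one
Product: 6 methyl (3R)-3-methyl-5-(6-oxocyclohex-1-en-1-yl)pentanoate, via alkylzinc iodide 5 (not isolated)
Conditions: Zn, LiCl, THF, 40 °C; then 4, Pd(OAc)2 (cat.), SPhos (cat.), THF, rt
Reagents that add atoms: none
Why: Negishi coupling: zinc insertion into the primary iodide tolerates the ester, and zerovalent palladium formed in situ couples the alkylzinc with the α-iodoenone, the bulky biaryl phosphine favouring reductive elimination over β-hydride loss.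

Step 4
Reactants: 6 methyl (3R)-3-methyl-5-(6-oxocyclohex-1-en-1-yl)pentanoate
Product: 8 methyl (3R)-5-[(1R,2R)-1,2-dimethyl-6-oxocyclohexyl]-3-methylpentanoate, via bromomagnesium enolate 7 (not isolated)
Conditions: MeMgBr (slow addition), Cu(OTf)2 (cat.), chiral imidazolinium salt (carbene ligand precursor, cat.), Et2O, −30 °C; then MeI, DMPU, −30 to 0 °C
Reagents that add atoms: methylmagnesium bromide, C[Mg]Br; iodomethane, CI
Why: Copper-catalysed asymmetric conjugate addition to the α-substituted cyclohexenone sets C8 (R) under catalyst control and gives the C9=C10 enolate regiospecifically, and methylation of this enolate anti to the adjacent C8 methyl sets C9 (R) with C20 trans to C17 and the side chain cis to C17.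

Step 5
Reactants: 8 methyl (3R)-5-[(1R,2R)-1,2-dimethyl-6-oxocyclohexyl]-3-methylpentanoate
Product: 10 methyl (3R)-5-[(1R,6R)-1,6-dimethyl-2-(trifluoromethanesulfonyloxy)cyclohex-2-en-1-yl]-3-methylpentanoate, via lithium enolate 9 (not isolated)
Conditions: LiN(SiMe3)2, THF, −78 °C; then N-(5-chloropyridin-2-yl)bis(trifluoromethanesulfonimide), −78 to 0 °C
Reagents that add atoms: N-(5-chloropyridin-2-yl)bis(trifluoromethanesulfonimide), FC(F)(F)S(=O)(=O)N(c1ccc(Cl)cn1)S(=O)(=O)C(F)(F)F
Why: C9 is quaternary, so the ketone (several pKa units more acidic than the ester) can enolize only toward C5, and O-triflation of the lithium enolate should give the C5=C10 enol triflate as a single regioisomer.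

Step 6
Reactants: 10 methyl (3R)-5-[(1R,6R)-1,6-dimethyl-2-(trifluoromethanesulfonyloxy)cyclohex-2-en-1-yl]-3-methylpentanoate; 11 5-bromo-2-methylpent-2-ene
Product: 13 methyl (3R)-5-[(1R,6R)-1,6-dimethyl-2-(4-methylpent-3-en-1-yl)cyclohex-2-en-1-yl]-3-methylpentanoate, via homoprenylzinc bromide 12 (not isolated)
Conditions: 11, Zn, LiCl, THF, 40 °C; then 10, Pd(OAc)2 (cat.), SPhos (cat.), THF/NMP, 50 °C
Reagents that add atoms: none
Why: Negishi coupling of the alkenyl triflate with the primary alkylzinc forms the C10–C1 bond, keeps the ring alkene at C5=C10, tolerates the ester and touches no stereocentre.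

Step 7
Reactants: 13 methyl (3R)-5-[(1R,6R)-1,6-dimethyl-2-(4-methylpent-3-en-1-yl)cyclohex-2-en-1-yl]-3-methylpentanoate
Product: 14 methyl (5S,8R,9R,13R)-halim-1(10)-en-15-oate
Conditions: SnCl4 (2 equiv), CF3CO2H (1.2 equiv), CH2Cl2, −78 °C; then Et3N at −78 °C, aq. NaHCO3
Reagents that add atoms: none
Why: The SnCl4-activated trifluoroacetic acid protonates the accessible side-chain alkene at C3 to give the tertiary C4 cation, which is captured by C5 of the ring B alkene to give the tertiary C10 (halimanyl) cation, and loss of H1 then installs the C1=C10 alkene, so the step is a net cycloisomerization. The closest known reaction type is the Brønsted/Lewis acid-promoted cation–olefin cyclization of 1,5-dienes used in terpene synthesis. Ring A (C10, C1, C2, C3, C4, C5) is closed by C4–C5 bond formation in a 6-endo-trig mode (with respect to the C5=C10 alkene) through a chair-like transition state; the 5-exo alternative at C10 would give a secondary cation and a spiro centre and is not expected. The new stereocentre C5 is controlled by the C9 quaternary centre: in the ring B half-chair that keeps the C8 methyl equatorial, the C9 side chain is pseudoaxial (which also relieves A(1,2) strain with the C10 substituent), so C4 should add to the opposite face, placing H5 cis to the side chain (5S). The step needs initiation at the side-chain alkene and proton loss toward C1 and not C5: protonation of the hindered ring alkene is reversible and leads to no favourable ring closure, and H5 is a shielded hydrogen flanked by the C4 gem-dimethyl group, so kinetic deprotonation at −78 °C followed by a basic quench before warming should favour the C1=C10 isomer.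

Step 8
Reactants: 14 methyl (5S,8R,9R,13R)-halim-1(10)-en-15-oate
Product: 15 (5S,8R,9R,13R)-halim-1(10)-en-15-oic acid
Conditions: LiOH, THF/MeOH/H2O, 40 °C; then cold 1 M HCl to pH 3
Reagents that add atoms: lithium hydroxide, [Li+].[OH-]
Why: Saponification of the unhindered methyl ester by acyl–oxygen cleavage; the alkene and all stereocentres are inert to aqueous hydroxide.

Step 9
Reactants: 15 (5S,8R,9R,13R)-halim-1(10)-en-15-oic acid; 16 (S)-solketal
Product: 17 [(4R)-2,2-dimethyl-1,3-dioxolan-4-yl]methyl (5S,8R,9R,13R)-halim-1(10)-en-15-oate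
Conditions: EDC·HCl, DMAP (cat.), CH2Cl2, 0 °C to rt
Reagents that add atoms: none
Why: Steglich esterification (carbodiimide activation, acyl transfer by DMAP) of the acid with the primary alcohol of (S)-solketal; the dioxolane stereocentre is not involved and corresponds to the (R)-configured C2 of the glyceryl ester.

Step 10
Reactants: 17 [(4R)-2,2-dimethyl-1,3-dioxolan-4-yl]methyl (5S,8R,9R,13R)-halim-1(10)-en-15-oate
Product: 18 (2R)-2,3-dihydroxypropyl (5S,8R,9R,13R)-halim-1(10)-en-15-oate
Conditions: AcOH/H2O (4:1), 40 °C
Reagents that add atoms: none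
Why: Mild acid-catalysed hydrolysis of the isopropylidene ketal should release the 1,2-diol without 1,2-acyl migration or isomerization of the hindered trisubstituted alkene.

Compound list
1 | monomethyl (R)-3-methylglutarate [(3R)-5-methoxy-3-methyl-5-oxopentanoic acid] | C[C@H](CC(=O)O)CC(=O)OC | starting material
2 | methyl (3R)-5-hydroxy-3-methylpentanoate | C[C@H](CCO)CC(=O)OC | intermediate
3 | methyl (3S)-5-iodo-3-methylpentanoate | C[C@H](CCI)CC(=O)OC | intermediate
4 | 2-iodocyclohex-2-en-1-one | O=C1CCCC=C1I | starting material
5 | [(3S)-5-methoxy-3-methyl-5-oxopentyl]zinc iodide (not isolated) | C[C@H](CC[Zn]I)CC(=O)OC | intermediate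
6 | methyl (3R)-3-methyl-5-(6-oxocyclohex-1-en-1-yl)pentanoate | C[C@H](CCC1=CCCCC1=O)CC(=O)OC | intermediate
7 | bromomagnesium enolate of the conjugate adduct, (6R)-6-methyl-2-oxidocyclohex-1-en-1-yl side-chain ester (not isolated) | C[C@H](CCC1=C(O[Mg]Br)CCC[C@H]1C)CC(=O)OC | intermediate
8 | methyl (3R)-5-[(1R,2R)-1,2-dimethyl-6-oxocyclohexyl]-3-methylpentanoate | C[C@H](CC[C@@]1(C)C(=O)CCC[C@H]1C)CC(=O)OC | intermediate
9 | lithium enolate of 8 (C5=C10 enolate, not isolated) | C[C@H](CC[C@@]1(C)C(O[Li])=CCC[C@H]1C)CC(=O)OC | intermediate
10 | methyl (3R)-5-[(1R,6R)-1,6-dimethyl-2-(trifluoromethanesulfonyloxy)cyclohex-2-en-1-yl]-3-methylpentanoate | C[C@H](CC[C@@]1(C)C(OS(=O)(=O)C(F)(F)F)=CCC[C@H]1C)CC(=O)OC | intermediate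
11 | 5-bromo-2-methylpent-2-ene | CC(C)=CCCBr | starting material
12 | (4-methylpent-3-en-1-yl)zinc bromide (not isolated) | CC(C)=CCC[Zn]Br | intermediate
13 | methyl (3R)-5-[(1R,6R)-1,6-dimethyl-2-(4-methylpent-3-en-1-yl)cyclohex-2-en-1-yl]-3-methylpentanoate | C[C@H](CC[C@@]1(C)C(CCC=C(C)C)=CCC[C@H]1C)CC(=O)OC | intermediate
14 | methyl (5S,8R,9R,13R)-halim-1(10)-en-15-oate [methyl (3R)-3-methyl-5-[(1R,2R,4aS)-1,2,5,5-tetramethyl-1,2,3,4,4a,5,6,7-octahydronaphthalen-1-yl]pentanoate] | C[C@H](CC[C@@]1(C)C2=CCCC(C)(C)[C@@H]2CC[C@H]1C)CC(=O)OC | intermediate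
15 | (5S,8R,9R,13R)-halim-1(10)-en-15-oic acid | C[C@H](CC[C@@]1(C)C2=CCCC(C)(C)[C@@H]2CC[C@H]1C)CC(=O)O | intermediate
16 | (S)-solketal [(4S)-2,2-dimethyl-1,3-dioxolan-4-yl]methanol | CC1(C)OC[C@H](CO)O1 | starting material
17 | [(4R)-2,2-dimethyl-1,3-dioxolan-4-yl]methyl (5S,8R,9R,13R)-halim-1(10)-en-15-oate | C[C@H](CC[C@@]1(C)C2=CCCC(C)(C)[C@@H]2CC[C@H]1C)CC(=O)OC[C@H]1COC(C)(C)O1 | intermediate
18 | (2R)-2,3-dihydroxypropyl (3R)-3-methyl-5-[(1R,2R,4aS)-1,2,5,5-tetramethyl-1,2,3,4,4a,5,6,7-octahydronaphthalen-1-yl]pentanoate | C[C@H](CC[C@@]1(C)C2=CCCC(C)(C)[C@@H]2CC[C@H]1C)CC(=O)OC[C@H](O)CO | target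

Total step count: 10. Longest linear sequence: 10 steps (1 to 18).

Steps most likely to fail

1. Step 7. What may go wrong:
- poor facial selectivity at C5, because the two ring B half-chairs are close in energy;
- proton loss toward C5, or acid-mediated migration of the alkene into the tetrasubstituted C5=C10 position;
- 1,2-hydride or 1,2-methyl shifts of the C10 cation;
- addition of trifluoroacetate to the side-chain alkene without ring closure.

Fallback (ring A closed by an aldol condensation, which fixes the alkene position): it sets out from ketone 8 and comes back at 14. Ketone 8 would be converted with Me3SiOTf and Et3N into the trimethylsilyl enol ether F1. A Mukaiyama–Michael addition of F1 to mesityl oxide (TiCl4, CH2Cl2, −78 °C) should attach the C4 quaternary carbon to C5 and give the 1,5-diketone F2. Attack is expected anti to the pseudoaxial C9 chain, and C5 is now epimerizable, so it can also be corrected by base equilibration. Intramolecular aldol condensation of the methyl ketone onto the C10 carbonyl (NaOMe, MeOH, reflux) would close ring A as the bicyclic enone F3 with the alkene fixed at C1=C10. Thioketalization (ethane-1,2-dithiol, BF3·OEt2) to the dithiolane F4 and desulfurization with deactivated Raney Ni would remove the C2 oxygen without moving the alkene and return to 14.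

2. Step 4. What may go wrong:
- intramolecular Claisen acylation of the magnesium enolate by the side-chain ester before methylation;
- attack of the Grignard reagent on the ester;
- insufficient enantioface control with a methyl nucleophile on an α-substituted enone.

Fallback (enolate generated only in the presence of the electrophile): it sets out from enone 6 and comes back at 8. Copper-catalysed asymmetric conjugate addition of Me3Al (Cu(O2CC4H3S), the thiophene-2-carboxylate, with a chiral phosphoramidite, Et2O, −30 °C) is ester-tolerant. The aluminium enolate would be trapped with Me3SiOTf as the trimethylsilyl enol ether F5. Regiospecific methylation of isolated F5 with MeI and benzyltrimethylammonium fluoride (THF, molecular sieves) would then give 8, again anti to the C8 methyl.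

3. Step 6. What may go wrong:
- slow oxidative addition or transmetalation at the hindered triflate next to the C9 quaternary centre, leading to reduction of the triflate;
- β-hydride loss from the alkylpalladium intermediate.

Fallback (carbonyl addition in place of cross-coupling): it sets out from ketone 8 and comes back at 14. The Grignard reagent from 11 (Mg, THF), transmetalated with CeCl3 at −78 °C, should add to the C10 carbonyl in preference to the ester and give the tertiary alcohol F6 (C10 epimers, of no consequence). Under the conditions of step 7, F6 would ionize to the C10 cation, which equilibrates by proton loss with diene 13 and then cyclizes, so the route is rejoined at 14.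

Further compounds
F1 | step 7 | trimethylsilyl enol ether of ketone 8 (C5=C10) | C[C@H](CC[C@@]1(C)C(O[Si](C)(C)C)=CCC[C@H]1C)CC(=O)OC
F2 | step 7 | methyl (3R)-5-[(1R,3S,6R)-1,6-dimethyl-3-(2-methyl-4-oxopentan-2-yl)-2-oxocyclohexyl]-3-methylpentanoate | C[C@H](CC[C@@]1(C)C(=O)[C@H](C(C)(C)CC(C)=O)CC[C@H]1C)CC(=O)OC
F3 | step 7 | methyl (5S,8R,9R,13R)-2-oxohalim-1(10)-en-15-oate | C[C@H](CC[C@@]1(C)C2=CC(=O)CC(C)(C)[C@@H]2CC[C@H]1C)CC(=O)OC
F4 | step 7 | 2,2-(ethane-1,2-diyldisulfanediyl) derivative (1,3-dithiolane) of F3 | C[C@H](CC[C@@]1(C)C2=CC3(SCCS3)CC(C)(C)[C@@H]2CC[C@H]1C)CC(=O)OC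
F5 | step 4 | methyl (3R)-3-methyl-5-[(6R)-6-methyl-2-(trimethylsilyloxy)cyclohex-1-en-1-yl]pentanoate | C[C@H](CCC1=C(O[Si](C)(C)C)CCC[C@H]1C)CC(=O)OC
F6 | step 6 | methyl (3R)-5-[(1R,6R)-2-hydroxy-1,6-dimethyl-2-(4-methylpent-3-en-1-yl)cyclohexyl]-3-methylpentanoate (C10 epimers) | C[C@H](CC[C@@]1(C)C(O)(CCC=C(C)C)CCC[C@H]1C)CC(=O)OC
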